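## Structural features

The target is a depside: two benzene rings joined by a single aryl ester, the carbonyl carbon of ring A being bound to O4 of ring B. Ring B is a 2,4-dioxygenated 6-pentylbenzoic acid (C1 carboxyl, free O2–H, acylated O4, pentyl at C6). Ring A is a 3-chloro-2-hydroxy-4-methoxy-6-pentylbenzoyl unit. There is no stereocentre and no ring fusion, so the problem is one of regiochemistry and of telling oxygens apart. The fragile points are the ortho-hydroxy acid of ring B (it can decarboxylate on heating or on long exposure to acid or base), the inter-ring ester (open to hydrolysis and transesterification under basic conditions) and the aryl chloride (it limits reductive deprotection). The real difficulty lies in ring B: O2 and O4 are similar phenols, yet only O4 may be acylated and the carboxyl must stay masked to the end. In ring A the chlorine must sit between the two oxygens, and only the oxygen para to the carbonyl may stay methylated. The key step uses the fact that the C1(carboxyl)–C6(pentyl) edge of ring B is a masked oct-2-ynoate, while C2–C5 with O2 and O4 correspond to a diene whose two oxygen-bearing carbons differ (ketene acetal and silyl enol ether), so ring B is formed with O2 as a methyl ether and O4 as a free phenol.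

## Logic of the disconnections

21 ⇒ 20. Three O–alkyl bonds are restored on 21: the methyl ethers on O2 of ring B and O2 of ring A, and the benzyl ester on the ring B carboxyl. All three alkyl groups sit on oxygens that flank or belong to a carbonyl, so one chelating Lewis acid can remove them together in the forward direction. The forward step must leave the O4 methyl ether of ring A, the inter-ring ester and the C–Cl bond untouched, and must run cold because 21 can decarboxylate.

20 ⇒ 12 + 18 (through 19). The inter-ring C(=O)–O4 bond is cut. This splits the molecule into two halves of similar size that are made in parallel. The forward acylation requires 12 to have exactly one free hydroxyl and 18 to carry no free hydroxyl when it is activated as 19.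

12 ⇒ 9 + 4. The ring bonds C1–C2 and C5–C6 of ring B are cut. This removes the whole aromatic ring and leaves two acyclic partners, with C1, C6, the carboxyl and the pentyl group in 4 and C2–C5 with both oxygens in 9. The forward cycloaddition must place 9 on 4 in one orientation only and must be followed by aromatization.

4 ⇒ 1 + 2 (through 3). The bond between the alkyne carbon and the ester carbonyl is cut. This leads to a terminal alkyne and a chloroformate that already carries the benzyl group. The forward step needs a clean monoacylation of the acetylide.

9 ⇒ 7 ⇒ 5 + 6 (through 8). The O–Si bond is cut first, then the C–C bond between the ketone carbonyl and the ketene acetal CH. The forward steps need C-acylation of the electron-rich alkene by 6 without loss of a methyl group, then regioselective enolization of 7 at its methyl group.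

18 ⇒ 17 ⇒ 16. The carboxyl is taken back to a formyl group and the ring-to-formyl C–C bond is cut. 16 is symmetrical, so its two open positions are equivalent and the forward electrophilic substitution has no regiochemical choice to make.

16 ⇒ 14 ⇒ 13 (through 15). The C–Cl bond between the two oxygens is cut, then the two O–CH3 bonds. The forward chlorination must go to the position flanked by both oxygens, which electrophilic chlorination would not favour, so it is done by directed metalation.

## Other disconnections considered

Alternative 1: The cut is at two substituent bonds of ring B, C6–pentyl and C1–carboxyl, with the aromatic ring bought intact as A1 (1-fluoro-3,5-dimethoxybenzene). In the forward direction A2 (pentyllithium, at least two equivalents) would metalate A1 between fluorine and methoxy. Loss of fluoride would give aryne A3 (3,5-dimethoxybenzyne). A second A2 would add to the aryne carbon remote from the flanking methoxy group, and carboxylation of the aryllithium would give A4 (2,4-dimethoxy-6-pentylbenzoic acid).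
- In favour: one flask installs both neighbouring carbon substituents on a commercial arene, and the direction of addition to a 3-alkoxyaryne is well understood.
- Against: both oxygens of A4 are methyl ethers. Chelation-controlled dealkylation would free O2, the wrong one, and O4 cannot be unmasked selectively. Exhaustive demethylation, re-esterification and a hydrogen-bond-controlled acylation would be needed. Metalation of A1 between the two methoxy groups would give an aryllithium that cannot eliminate. The product aryllithium can also add to further A3, and A2 is not a routinely stocked reagent.
- Comparison: on structure the chosen plan is better, since 12 arrives with O2 and O4 differentiated and the carboxyl as its benzyl ester. On mechanism the two are equal: both regiochemistries rest on polarization. Alternative 1 is better on step count to the ring B carbon skeleton (one step against four), but the re-differentiation of the oxygens would probably cancel that gain.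

Alternative 2: The cut is at C1–C6 and C2–C3 of ring B at the cyclohexanedione oxidation level. In the forward direction NaOCH2Ph would promote Michael addition of A5 (dibenzyl malonate) to A6 ((E)-non-3-en-2-one), then Claisen closure of the methyl ketone enolate onto one ester, to give A7 (benzyl 2,4-dioxo-6-pentylcyclohexane-1-carboxylate). A separate dehydrogenation would then aromatize the ring.
- In favour: cheap reagents, no organolithium and no sealed-tube heating. The Michael step fixes the pentyl position, so the alternative equals the chosen plan in regiochemical certainty and is better in cost and robustness of ring formation.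
- Against: A7 is two oxidation levels below the arene. Halogen-based aromatization of an electron-rich dione risks nuclear halogenation. The resulting ring B would have both phenols free, so acylation at O4 would depend on the O2–H hydrogen bond to the ester carbonyl.
- Comparison: on structure the chosen plan is better, but only modestly, because hydrogen-bond-controlled acylation is usually workable. Alternative 2 is better on step economy: about two steps to a ring B coupling partner against four, and one methyl ether fewer to cleave at the end. The chosen plan needs no oxidant and leaves no ambiguity about the acylation site.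

Alternative 3: The cut is in ring A, at C3–C4 and C1–C6. In the forward direction TiCl4 would promote a [3+3] cyclocondensation of A8 (4-chloro-1-methoxy-1,3-bis(trimethylsilyloxy)buta-1,3-diene) with A9 (1,1,1-trimethoxyoctan-3-one) to give A10 (methyl 3-chloro-2-hydroxy-4-methoxy-6-pentylbenzoate) after aromatization. It addresses ring A only, so it would replace steps 5–8 and does not compete with the ring B cycloaddition.
- In favour: chlorine, hydroxyl, methoxy, pentyl and carboxyl are all placed by the connectivity of the acyclic partners, and O2 of ring A is free while O4 is methylated. On both points it is the equal or the better of the chosen ring A sequence, and it needs no organolithium.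
- Against: A8 and A9 each have to be made in about two steps. The chlorine lowers the nucleophilicity of the diene terminus that must attack the orthoester carbon. A10 is a hindered, hydrogen-bonded methyl salicylate, so its saponification would be slow and forcing. The free O2–H would then have to be carried through acid activation or protected again.
- Comparison: on regiochemical security the two are equal (directed metalation on a symmetrical arene against connectivity of the partners). On mechanism the chosen sequence uses uniformly routine aromatic chemistry. On step economy the chosen ring A sequence is shorter (four steps from 13 against about six).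

Key step: step 4

Remark on the chemistry: the target has no stereocentre, so no step sets one. Electrophilic chlorination of 14 would be expected para to a methoxy group (C4) and not between the two oxygens, so the chlorine is placed at C2 by directed lithiation.

## Route

Step 1
Reactants: 1 hept-1-yne; 2 benzyl chloroformate
Product: 4 benzyl oct-2-ynoate, via lithium hept-1-yn-1-ide 3 (not isolated)
Conditions: n-BuLi, THF, −78 °C; then 2, −78 → 0 °C
Reagents that add atoms: none
Why: Deprotonation of the terminal alkyne gives acetylide 3, which undergoes acyl substitution at the chloroformate carbonyl (alkynylation of a chloroformate). Low temperature and addition of 3 to excess 2 should prevent a second addition to the ynoate.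

Step 2
Reactants: 5 1,1-dimethoxyethene; 6 acetyl chloride
Product: 7 4,4-dimethoxybut-3-en-2-one
Conditions: Et3N, Et2O, −20 °C → rt (6 added slowly to 5 and Et3N)
Reagents that add atoms: none
Why: The electron-rich ketene acetal is C-acylated by the acid chloride (acylation of a ketene acetal, the enol-ether counterpart of a Friedel–Crafts acylation). Et3N removes the acidic proton of the dialkoxycarbenium intermediate and restores the ketene acetal in conjugation with the ketone.

Step 3
Reactants: 7 4,4-dimethoxybut-3-en-2-one
Product: 9 1,1-dimethoxy-3-(trimethylsilyloxy)buta-1,3-diene, via lithium 4,4-dimethoxybuta-1,3-dien-2-olate 8 (not isolated)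
Conditions: LiN(iPr)2, THF, −78 °C; then Me3SiCl, −78 °C → rt; distillation under reduced pressure
Reagents that add atoms: chlorotrimethylsilane, C[Si](C)(C)Cl
Why: The methyl ketone is the only enolizable position, so kinetic deprotonation by the hindered amide gives cross-conjugated enolate 8, which is silylated on oxygen (silyl enol ether formation). The moisture-sensitive diene should be distilled and used promptly.

Step 4
Reactants: 9 1,1-dimethoxy-3-(trimethylsilyloxy)buta-1,3-diene; 4 benzyl oct-2-ynoate
Product: 12 benzyl 4-hydroxy-2-methoxy-6-pentylbenzoate, via cyclohexadiene cycloadduct 10 (not isolated), via aryl trimethylsilyl ether 11 (not isolated)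
Conditions: 9 (excess), neat, sealed tube, 130 °C; then 1 M HCl, THF, rt
Reagents that add atoms: none
Why: The reaction is a thermal Diels–Alder cycloaddition of an electron-rich 1,1-dialkoxy-3-silyloxybutadiene with an acetylenic ester, the closest known reaction type being the formation of 4-hydroxy-2-alkoxybenzoates from such dienes and 2-alkynoates. Bond formation is asynchronous: the unsubstituted CH2 terminus of 9, which carries the largest HOMO coefficient as the beta-carbon of the silyl enol ether, bonds first to the pentyl-bearing beta-carbon of 4 (ring bond C5–C6), and the ketene acetal carbon then bonds to the alpha-carbon (ring bond C1–C2). Ring B is thus closed intermolecularly in a [4+2] mode, both new bonds arising from one diene–dienophile encounter, to give the cyclohexa-1,4-diene 10. In 10 a ring CH2 lies across the ring from the dimethyl ketal carbon, so 1,4-elimination of methanol, driven by aromatization, should follow at the reaction temperature and give aryl silyl ether 11; dilute acid then cleaves the O–Si bond to release the phenol. No stereocentre is formed. The selectivity needed is the orientation of the unsymmetrical diene on the ynoate, and it is secured by the matched polarization of the partners (nucleophilic CH2 terminus against electrophilic beta-carbon), which the beta-pentyl group slows but does not reverse; the low dienophilicity is met by excess diene, absence of solvent and prolonged heating. The same event tells the two oxygens apart, since the ketene acetal carbon keeps one methoxy group as the O2 methyl ether while the silyl enol ether oxygen becomes the free O4 phenol.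

Step 5
Reactants: 13 olivetol (5-pentylbenzene-1,3-diol)
Product: 14 1,3-dimethoxy-5-pentylbenzene
Conditions: CH3I, K2CO3, acetone, reflux
Reagents that add atoms: iodomethane, CI
Why: Williamson ether synthesis on both phenols; the carbonate base gives O-alkylation and is not strong enough to promote C-alkylation to a significant extent.

Step 6
Reactants: 14 1,3-dimethoxy-5-pentylbenzene
Product: 16 2-chloro-1,3-dimethoxy-5-pentylbenzene, via 2-lithio-1,3-dimethoxy-5-pentylbenzene 15 (not isolated)
Conditions: n-BuLi, THF, 0 °C → rt; then C2Cl6, −78 °C → rt
Reagents that add atoms: hexachloroethane, ClC(Cl)(Cl)C(Cl)(Cl)Cl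
Why: Directed ortho-metalation: the hydrogen flanked by both methoxy groups is the most acidic ring position and the lithium is held by both oxygens, so 15 should form at C2 only. Chlorine transfer from hexachloroethane then fixes the chlorine between the two oxygens.

Step 7
Reactants: 16 2-chloro-1,3-dimethoxy-5-pentylbenzene
Product: 17 3-chloro-2,4-dimethoxy-6-pentylbenzaldehyde
Conditions: Cl2CHOCH3, TiCl4, CH2Cl2, −20 → 0 °C; then ice–water
Reagents that add atoms: dichloromethyl methyl ether, COC(Cl)Cl; water, O
Why: Rieche formylation (Friedel–Crafts substitution by a chloromethoxycarbenium ion, then hydrolysis). The two open ring positions of 16 are equivalent, each ortho to one methoxy group and para to the other, and the aldehyde deactivates the ring against a second substitution.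

Step 8
Reactants: 17 3-chloro-2,4-dimethoxy-6-pentylbenzaldehyde
Product: 18 3-chloro-2,4-dimethoxy-6-pentylbenzoic acid
Conditions: NaClO2, NaH2PO4, 2-methylbut-2-ene, t-BuOH–H2O, rt
Reagents that add atoms: sodium chlorite, [Na+].[O-]Cl=O
Why: Pinnick oxidation: chlorous acid adds to the aldehyde and fragments to the acid. The alkene scavenger removes the hypochlorous acid formed, which would otherwise chlorinate the free C5 position of the electron-rich ring.

Step 9
Reactants: 18 3-chloro-2,4-dimethoxy-6-pentylbenzoic acid; 12 benzyl 4-hydroxy-2-methoxy-6-pentylbenzoate
Product: 20 benzyl 4-[(3-chloro-2,4-dimethoxy-6-pentylbenzoyl)oxy]-2-methoxy-6-pentylbenzoate, via 3-chloro-2,4-dimethoxy-6-pentylbenzoyl chloride 19 (not isolated)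
Conditions: (COCl)2, DMF (cat.), CH2Cl2, 0 °C → rt, evaporate; then 12, Et3N, DMAP (cat.), CH2Cl2, 0 °C → rt
Reagents that add atoms: none
Why: The acid is converted into acid chloride 19 through the chloroiminium species formed from DMF, and 19 acylates the phenoxide of 12 under nucleophilic catalysis (esterification by an acyl chloride). Only O4 of ring B can react, because O2 is a methyl ether and the carboxyl is a benzyl ester.

Step 10
Reactants: 20 benzyl 4-[(3-chloro-2,4-dimethoxy-6-pentylbenzoyl)oxy]-2-methoxy-6-pentylbenzoate
Product: 21 4-[(3-chloro-2-hydroxy-4-methoxy-6-pentylbenzoyl)oxy]-2-hydroxy-6-pentylbenzoic acid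
Conditions: BCl3 (excess), CH2Cl2, −78 → 0 °C; then cold H2O
Reagents that add atoms: none
Why: Chelation-controlled Lewis acid dealkylation: BCl3 bound to a carbonyl oxygen reaches the ortho methoxy group through a six-membered chelate and chloride removes the methyl group, which should happen at O2 of ring B and O2 of ring A, while the benzyl ester is cleaved at its benzylic C–O bond. The O4 methyl ether of ring A has no carbonyl neighbour and the inter-ring aryl ester has no alkyl group to lose, so both should survive; the cold, non-basic work-up protects the ortho-hydroxy acid from decarboxylation.

## Compound list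

1 | hept-1-yne | CCCCCC#C | starting material
2 | benzyl chloroformate | O=C(Cl)OCc1ccccc1 | starting material
3 | lithium hept-1-yn-1-ide | [Li]C#CCCCCC | intermediate
4 | benzyl oct-2-ynoate | CCCCCC#CC(=O)OCc1ccccc1 | intermediate
5 | 1,1-dimethoxyethene | C=C(OC)OC | starting material
6 | acetyl chloride | CC(=O)Cl | starting material
7 | 4,4-dimethoxybut-3-en-2-one | CC(=O)C=C(OC)OC | intermediate
8 | lithium 4,4-dimethoxybuta-1,3-dien-2-olate | [Li+].[O-]C(=C)C=C(OC)OC | intermediate
9 | 1,1-dimethoxy-3-(trimethylsilyloxy)buta-1,3-diene | COC(OC)=CC(=C)O[Si](C)(C)C | intermediate
10 | benzyl 6,6-dimethoxy-2-pentyl-4-(trimethylsilyloxy)cyclohexa-1,4-diene-1-carboxylate | CCCCCC1=C(C(=O)OCc2ccccc2)C(OC)(OC)C=C(O[Si](C)(C)C)C1 | intermediate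
11 | benzyl 2-methoxy-6-pentyl-4-(trimethylsilyloxy)benzoate | CCCCCc1cc(O[Si](C)(C)C)cc(OC)c1C(=O)OCc1ccccc1 | intermediate
12 | benzyl 4-hydroxy-2-methoxy-6-pentylbenzoate | CCCCCc1cc(O)cc(OC)c1C(=O)OCc1ccccc1 | intermediate
13 | olivetol (5-pentylbenzene-1,3-diol) | CCCCCc1cc(O)cc(O)c1 | starting material
14 | 1,3-dimethoxy-5-pentylbenzene | CCCCCc1cc(OC)cc(OC)c1 | intermediate
15 | 2-lithio-1,3-dimethoxy-5-pentylbenzene | [Li]c1c(OC)cc(CCCCC)cc1OC | intermediate
16 | 2-chloro-1,3-dimethoxy-5-pentylbenzene | CCCCCc1cc(OC)c(Cl)c(OC)c1 | intermediate
17 | 3-chloro-2,4-dimethoxy-6-pentylbenzaldehyde | CCCCCc1cc(OC)c(Cl)c(OC)c1C=O | intermediate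
18 | 3-chloro-2,4-dimethoxy-6-pentylbenzoic acid | CCCCCc1cc(OC)c(Cl)c(OC)c1C(=O)O | intermediate
19 | 3-chloro-2,4-dimethoxy-6-pentylbenzoyl chloride | CCCCCc1cc(OC)c(Cl)c(OC)c1C(=O)Cl | intermediate
20 | benzyl 4-[(3-chloro-2,4-dimethoxy-6-pentylbenzoyl)oxy]-2-methoxy-6-pentylbenzoate | CCCCCc1cc(OC(=O)c2c(CCCCC)cc(OC)c(Cl)c2OC)cc(OC)c1C(=O)OCc1ccccc1 | intermediate
21 | 4-[(3-chloro-2-hydroxy-4-methoxy-6-pentylbenzoyl)oxy]-2-hydroxy-6-pentylbenzoic acid | CCCCCc1cc(OC(=O)c2c(CCCCC)cc(OC)c(Cl)c2O)cc(O)c1C(=O)O | target

## Step count and least certain steps

Total: 10 steps. Longest linear sequence: 6 steps (13 → 14 → 16 → 17 → 18 → 20 → 21, steps 5–10). The ring B arm is 5 steps in its longest line (steps 2, 3, 4, 9, 10), with step 1 in parallel.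

Step 4 (key step). The cycloaddition may be too slow: the beta-pentyl group lowers the dienophilicity of 4, and 9 may be lost to hydrolysis or thermal self-condensation before it reacts. Fallback, setting out from 13 and returning at 21: carboxylation of 13 with magnesium methyl carbonate, Mg(OCO2CH3)2, in DMF at about 120 °C (a chelation-directed Kolbe–Schmitt-type carboxylation) to 2,4-dihydroxy-6-pentylbenzoic acid F1. Alkylation of the carboxylate with benzyl bromide and KHCO3 in DMF then gives benzyl 2,4-dihydroxy-6-pentylbenzoate F2. Acylation of F2 with 19 (Et3N, DMAP, CH2Cl2) should go to the 4-hydroxyl, which is not hydrogen-bonded, and give benzyl 4-[(3-chloro-2,4-dimethoxy-6-pentylbenzoyl)oxy]-2-hydroxy-6-pentylbenzoate F3. BCl3 in CH2Cl2 then removes the ring A O2 methyl group and the benzyl group to give 21. This gives up the covalent differentiation of O2 and O4 and relies on the hydrogen bond.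

Step 2. Et3N may dehydrochlorinate 6 to a ketene faster than the ketene acetal is acylated, and chloride may demethylate the dialkoxycarbenium intermediate before it is deprotonated. Fallback, setting out from 6 and returning at 7: AlCl3-promoted addition of 6 to 1,1-dichloroethene in CH2Cl2 to 4,4,4-trichlorobutan-2-one F4, which loses hydrogen chloride on distillation to give 4,4-dichlorobut-3-en-2-one F5. Double addition–elimination with NaOCH3 in methanol then gives 7.

Step 7. The Lewis acid may remove the methyl group from the methoxy group next to the new formyl group, and the chlorine-deactivated ring may react sluggishly. Fallback, setting out from 16 and returning at 18: bromination with N-bromosuccinimide in acetonitrile at the only kind of open position to 1-bromo-3-chloro-2,4-dimethoxy-6-pentylbenzene F6. Bromine–lithium exchange with n-BuLi in THF at −78 °C gives (3-chloro-2,4-dimethoxy-6-pentylphenyl)lithium F7, and carboxylation with CO2 and acidic work-up gives 18 directly, without the aldehyde.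

Step 9. Acyl transfer from the doubly ortho-substituted 19 may be slow, so hydrolysis of 19 during the reaction could compete. Fallback, setting out from 18 and 12 and returning at 20: trifluoroacetic anhydride in toluene at rt converts 18 into 3-chloro-2,4-dimethoxy-6-pentylbenzoic trifluoroacetic anhydride F8. F8 ionizes to the stabilized aroyl cation, which acylates the phenol of 12 under acidic conditions without a tetrahedral intermediate at the hindered carbonyl.

Step 10. The benzyl ester may be cleaved incompletely at a temperature at which the methyl ethers already react, and forcing the reaction may cause loss of the ring A O4 methyl group or decarboxylation during work-up. Fallback, setting out from 20 and returning at 21: hydrogenolysis over palladium on carbon (Pd/C, H2, ethyl acetate, rt, stopped at consumption of 20 to spare the aryl chloride) to 4-[(3-chloro-2,4-dimethoxy-6-pentylbenzoyl)oxy]-2-methoxy-6-pentylbenzoic acid F9. BCl3 in CH2Cl2 at −78 → −20 °C then has only the two carbonyl-flanking methyl ethers to cleave and gives 21.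

## Further compounds

F1 | step 4 | 2,4-dihydroxy-6-pentylbenzoic acid | CCCCCc1cc(O)cc(O)c1C(=O)O
F2 | step 4 | benzyl 2,4-dihydroxy-6-pentylbenzoate | CCCCCc1cc(O)cc(O)c1C(=O)OCc1ccccc1
F3 | step 4 | benzyl 4-[(3-chloro-2,4-dimethoxy-6-pentylbenzoyl)oxy]-2-hydroxy-6-pentylbenzoate | CCCCCc1cc(OC(=O)c2c(CCCCC)cc(OC)c(Cl)c2OC)cc(O)c1C(=O)OCc1ccccc1
F4 | step 2 | 4,4,4-trichlorobutan-2-one | CC(=O)CC(Cl)(Cl)Cl
F5 | step 2 | 4,4-dichlorobut-3-en-2-one | CC(=O)C=C(Cl)Cl
F6 | step 7 | 1-bromo-3-chloro-2,4-dimethoxy-6-pentylbenzene | CCCCCc1cc(OC)c(Cl)c(OC)c1Br
F7 | step 7 | (3-chloro-2,4-dimethoxy-6-pentylphenyl)lithium | [Li]c1c(CCCCC)cc(OC)c(Cl)c1OC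
F8 | step 9 | 3-chloro-2,4-dimethoxy-6-pentylbenzoic trifluoroacetic anhydride | CCCCCc1cc(OC)c(Cl)c(OC)c1C(=O)OC(=O)C(F)(F)F
F9 | step 10 | 4-[(3-chloro-2,4-dimethoxy-6-pentylbenzoyl)oxy]-2-methoxy-6-pentylbenzoic acid | CCCCCc1cc(OC(=O)c2c(CCCCC)cc(OC)c(Cl)c2OC)cc(OC)c1C(=O)O
A1 | alternative 1 | 1-fluoro-3,5-dimethoxybenzene | COc1cc(F)cc(OC)c1
A2 | alternative 1 | pentyllithium | [Li]CCCCC
A3 | alternative 1 | 3,5-dimethoxybenzyne | COC1=CC(OC)=CC#C1
A4 | alternative 1 | 2,4-dimethoxy-6-pentylbenzoic acid | CCCCCc1cc(OC)cc(OC)c1C(=O)O
A5 | alternative 2 | dibenzyl malonate | O=C(CC(=O)OCc1ccccc1)OCc1ccccc1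
A6 | alternative 2 | (E)-non-3-en-2-one | CCCCC/C=C/C(C)=O
A7 | alternative 2 | benzyl 2,4-dioxo-6-pentylcyclohexane-1-carboxylate (stereoisomer and tautomer mixture) | CCCCCC1CC(=O)CC(=O)C1C(=O)OCc1ccccc1
A8 | alternative 3 | 4-chloro-1-methoxy-1,3-bis(trimethylsilyloxy)buta-1,3-diene | COC(O[Si](C)(C)C)=CC(O[Si](C)(C)C)=CCl
A9 | alternative 3 | 1,1,1-trimethoxyoctan-3-one | CCCCCC(=O)CC(OC)(OC)OC
A10 | alternative 3 | methyl 3-chloro-2-hydroxy-4-methoxy-6-pentylbenzoate | CCCCCc1cc(OC)c(Cl)c(O)c1C(=O)OC
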